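(The constants come from no measurement.)

Read the constants first, 3.8 /s for release of product and 3000 /M/s for trapping, because they tell you whether the next run is worth dosing at all.

| flask | substrate | coupling partner | capture agent | free catalyst | time | remark |
|---|---|---|---|---|---|---|
| south-west | 2.0 × 10⁻⁴ M | 0.400 mM (fed, over 1.0 min) | 0.0600 mM | 6.6 µM | 80 s | all else is in the flask from the start; the feed brings no volume worth counting |
| north | 2.0 × 10⁻⁴ M (fed, over 1.0 min) | 0.400 mM | 0.0600 mM | 6.6 µM | 80 s | all else is in the flask from the start; the feed brings no volume worth counting |
| south-east | 2.0 × 10⁻⁴ M | 0.400 mM | 0.0600 mM | 6.6 µM | 80 s | everything together at the start |
| west | 2.0 × 10⁻⁴ M (in portions, 5, over 1.0 min) | 0.400 mM | 0.0600 mM | 6.6 µM | 80 s | first portion at the start, last at 1.0 min |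

    substrate + catalyst intermediate A → catalyst intermediate B (k1 = 27000 /M/s)
    catalyst intermediate A → spent catalyst B (k2 = 0.050 /s)
    coupling partner + free catalyst ⇌ catalyst intermediate A (K3 = 310 /M, k3 = 11000 /M/s)
    catalyst intermediate B → free catalyst + product (k4 = 3.8 /s)
    catalyst intermediate B + capture agent → trapped intermediate (k5 = 3000 /M/s)
    free catalyst + product → spent catalyst A (k6 = 210 /M/s)

1. which flask leads in amount of product, in percent of the substrate charged ("all alike" within 1.5 percentage points) (south-west / north / south-east / west / all alike)
2. how much product is there at the end, in percent of the substrate charged: south-west
3. how much product is there at the end, in percent of the substrate charged: north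
4. how much product is there at the end, in percent of the substrate charged: south-east
5. how much product is there at the end, in percent of the substrate charged: west

Free catalyst picks up coupling partner, then substrate, and catalyst intermediate B either releases product or meets capture agent. Both branches leave the same intermediate, so divide one rate by the other and both its concentration and time drop out. Call the result N, the product released per catalyst trapped, 21.1: the release constant over the trapping constant times 0.0600 mM of capture agent. This is a turnover number, reckoned at this level of capture agent. What gets dosed is substrate or coupling partner, and capture agent, charged at the start at 9.09 times the catalyst, barely falls, so N holds across the recipes.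

Now multiply. With the whole catalyst charge trapped, N times 6.6 µM gives product worth 69.7% of the substrate charged. That is less than the charge, so on this reckoning catalyst, not substrate, is the limiting reagent, and product is this ceiling times the share of catalyst that ends trapped.

What the recipes move is that share. Catalyst intermediate A can also die to spent catalyst B, and the same division gives 0.195 spent per catalyst trapped at full substrate, but 0.390 at half that substrate. So dosing substrate diverts catalyst away from the productive branch. Dosed coupling partner I cannot price this way, and my reckoning gives a ceiling and a direction, not a percentage for each flask. I commit to this: charge everything together, and if you want more product, raise the catalyst, since the ceiling grows with it.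

The forecast put south-east first at 36.4%, with 31% for south-west, 28.3% for north and 28.8% for west, and its ground is that with feeding “more catalyst is lost per turnover”.

The simulation puts south-east first at 36.1%, ahead of 30.6% in south-west, 27.6% in north and 27.4% in west. Product over the ceiling implies 51.8% of the catalyst trapped in south-east, and after 80.0 s that flask holds 51.4% as trapped intermediate. Take a neighbour of west charged with 2.6 × 10⁻⁵ M of free catalyst: its product, 54.8% of the substrate charged, divided by N implies 20.0% of its catalyst trapped, and after 80.0 s trapped intermediate stands there at 20.9%.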